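Gamma ended with more J than beta, 21.0 % of the X charged against 12.5 %, and gamma also carried the lower loading of G, 0.005 mol% against 0.01 mol%.

| flask | X | G | remark | time |
|---|---|---|---|---|
| alpha | 17 mM | 0.01 mol% | run made earlier |  |
| beta | 26 mM | 0.01 mol% | run made earlier |  |
| gamma | 34 mM | 0.005 mol% | run made earlier |  |
| flask | 34 mM | 0.01 mol% |  | 10 min |

| run | time / min | X / % | Q / % | J / % |
|---|---|---|---|---|
| alpha | 1.33 | 0 | 85.7 | 14.5 |
| alpha | 2.50 | 0.1 | 86.6 | 13.7 |
| alpha | 4.00 | 0 | 86.6 | 13.3 |
| alpha | 5.00 | 0 | 85.5 | 14.2 |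
| alpha | 6.00 | 0.3 | 85.7 | 14.3 |
| beta | 0.500 | 0 | 87.8 | 12.7 |
| beta | 1.50 | 0 | 87.8 | 12.0 |
| beta | 3.00 | 0 | 88.4 | 12.7 |
| beta | 4.00 | 0.1 | 87.1 | 13.7 |
| beta | 6.00 | 0.5 | 87.1 | 12.5 |
| gamma | 0.500 | 0.7 | 77.4 | 21.8 |
| gamma | 0.833 | 0.9 | 78.3 | 21.9 |
| gamma | 1.50 | 0 | 78.1 | 21.6 |
| gamma | 3.00 | 0.7 | 78.6 | 21.3 |
| gamma | 6.00 | 0.4 | 78.5 | 21.0 |

(scatter of a reading: 0.5 percentage points)

- the reaction counts as stopped when no species that holds the X changes by six tenths of a point or more over the second half of the time

1. which holds at 10 min: what has brought the reaction to rest, or that it has not come to rest (it is still moving / forward and back rates have come level / all of X has reacted)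
2. share of the X used up at 10 min
3. Q at 10 min, in percent of the X charged
4. J at 10 min, in percent of the X charged

The flask was gamma's charge of X with twice gamma's loading of G, so I started from gamma. Gamma read 0.7 % of X at 0.500 min and 0.4 % at 6.00 min, against a scatter of 0.5 percentage points, so I expected no X worth reading in the flask at 10 min. The question was the split. The ratio of the two products is an average over the run and needs no clock, so I worked with that ratio. Over gamma's readings it stood at 3.63. I called this Q per J, the Q made for each J made, a selectivity factor.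

I assumed that Q's route ran in proportion to G and that J's route needed none. In one extreme, G added nothing and the flask repeated gamma's split, with 21.6 % J. In the other, Q's route outran J's so far that J fell to half of that, 10.8 %. Doubling Q per J gave 7.27, so I committed to 12.1 % J, below the first extreme and above the second.

The forecast said all of X has reacted, with 99.8 % of X used, 88 % Q and 12 % J, noting that “Halving the enzyme at 34 mM X sharply raises J”. It fitted a power law across the runs, whereas I reckoned from gamma.

The flask gave this result: all of X has reacted, with 100 % of X used, 87.6 % Q and 12.4 % J.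

    X + G → Q + G, rate k1*[X]*[G]/(1 + ([X]/Km1) + ([X]/Ksi1)^2) (0.0770 M, 17.0 mM, k = 1.80 × 10⁵ M⁻¹ s⁻¹)
    X → J (k = 0.0350 s⁻¹)

The flask's Q per J was therefore 7.08, against the 7.27 I had reckoned from gamma's 3.63. At the start, X went to Q at 3.2 times its rate of loss to J, which is lower than that whole-run ratio. Scaling gamma's Q per J to the neighbouring flask with 0.006 mol% of G gave 4.36, or 18.7 % J. That neighbouring flask stood at 18.8 % J at 10.0 min.

All runs come from a simulation on assumed constants, and the scatter is random.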